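The complex with two exchanged is the product we want, and we ask how much of it stands after 2.5 d as the charge of starting complex grows.

| setting | larch | elm | maple | north-west | south-west | east | south | north-east |
|---|---|---|---|---|---|---|---|---|
| starting complex | 0.017 M | 0.037 M | 0.088 M | 0.015 M | 0.020 M | 0.030 M | 0.050 M | 0.080 M |
| incoming ligand | 0.060 M | 0.060 M | 0.060 M | 0.0600 M | 0.0600 M | 0.0600 M | 0.0600 M | 0.0600 M |
| leaving ligand | 0.10 M | 0.10 M | 0.10 M | 0.100 M | 0.100 M | 0.100 M | 0.100 M | 0.100 M |
| remark | run made earlier | run made earlier | run made earlier |  |  |  |  |  |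
| time |  |  |  | 2.5 d | 2.5 d | 2.5 d | 2.5 d | 2.5 d |

| larch: time / d | larch: complex with two exchanged / % | elm: time / d | elm: complex with two exchanged / % | maple: time / d | maple: complex with two exchanged / % |
|---|---|---|---|---|---|
| 0.208 | 22.9 | 0.333 | 13.3 | 0.625 | 3.9 |
| 0.500 | 16.2 | 0.833 | 8.3 | 1.25 | 1.0 |
| 1.04 | 8.6 | 1.67 | 3.1 | 2.08 | 0.4 |
| 2.50 | 2.5 | 2.50 | 1.0 | 2.50 | 0.2 |

(each reading ± 0.5 percentage points)

- "hardly changes" means that all values lie within two and a half points (for a concentration: within two and a half percent of the largest)

* [complex with two exchanged] at the end for north-west, south-west, east, south, north-east, in this order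
* the shape of the row from first to last (falls, then rises / rises all the way / rises, then falls / falls all the way / hardly changes)

The time scales can be read from the larch run. The first rung is the build-up of the product: at 0.208 d the larch percentage stands at 22.9 %, and at the next reading it stands lower. The next rung is the fall. From 16.2 % at 0.500 d to 2.5 % at 2.50 d the larch run gives 0.934 d⁻¹ as the mean fall constant, the logarithm of the ratio of two readings over the time between them, an apparent first-order constant. Its half-time is 0.742 d. The last rung is the asked time itself, which is 3.37 of these larch half-times, so the end value lies on the tail of the fall.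

The elm tail reads badly: its last reading is 1.0 %, with a scatter of 0.5 percentage points. We therefore take elm's higher reading, 8.3 % at 0.833 d, and carry it to the end with the mean constant of the larch run, on the assumption that this constant holds in elm too, and our estimate of c of the product in elm comes to 6.47 × 10⁻⁴ M.

The mean replaces a curve, so we check the error. The early larch stretch gives 1.19 d⁻¹ and the late one 0.846 d⁻¹, and these put elm between 4.26 × 10⁻⁴ M and 7.49 × 10⁻⁴ M. The last larch reading comes to 4.25 × 10⁻⁴ M and the last maple reading to 1.76 × 10⁻⁴ M, so we expect a rise and then a fall.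

The forecast gives 3.600 × 10⁻⁴ M, 3.900 × 10⁻⁴ M, 4.000 × 10⁻⁴ M, 3.700 × 10⁻⁴ M and 2.600 × 10⁻⁴ M, with the shape rises, then falls, and warns that “The early rise is small compared with the noise”. Our elm estimate stands higher than each of its values.

The flask gives 4.21 × 10⁻⁴ M, 5.03 × 10⁻⁴ M, 5.92 × 10⁻⁴ M, 5.21 × 10⁻⁴ M and 2.32 × 10⁻⁴ M, so the row rises, then falls, with its top in east.

    starting complex + incoming ligand ⇌ leaving ligand + complex with one exchanged (K = 0.760, k = 0.00390 L mol⁻¹ s⁻¹)
    complex with one exchanged + incoming ligand ⇌ leaving ligand + complex with two exchanged (K = 3.70, k = 0.00750 L mol⁻¹ s⁻¹)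
    complex with one exchanged → side product (k = 5.80 × 10⁻⁵ s⁻¹)
    complex with two exchanged → over-reaction product (k = 1.60 × 10⁻⁶ s⁻¹)
    starting complex → decomposition product (k = 3.50 × 10⁻⁸ s⁻¹)

At the end, 14 % of the incoming ligand is left in north-east, against 75 % in north-west. Over the second half of north-west, the larch fall constant 0.934 d⁻¹ carries 8.71 % to 2.71 %, and the flask holds 2.80 %. In east it carries 5.94 % to 1.85 %, and the flask holds 1.97 %.

(The runs stem from a simulated flask for an exercise.)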